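The target is cut at the central methylene into two benzophenones that share the phloroglucinol ring (ring A: 2,6-di-OH, 4-OMe) and differ only at O-2′ of the orcinol ring (ring B). Ring B of the methoxy half is built, not carried: a 1-arylbut-2-yn-1-one takes up a 1,1-dimethoxy-3-siloxybutadiene and, after loss of methanol, delivers in one operation the arene with OMe at C2′ (ortho to the ketone carbon C1′), OH at C4′ (para) and methyl at C6′. The precursor is the ynone made from 2,6-bis(benzyloxy)-4-methoxybenzaldehyde; the same ynone and a mixed methyl silyl ketene acetal diene give the dihydroxy half.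

Key step: step 8

Assumption: 1-methoxy-1,3-bis(trimethylsilyloxy)buta-1,3-diene (17) is taken as a purchased reagent, and salts that are only neutralised on work-up (alkoxides, phenoxides, ammonium salts) are not counted as intermediates.

Step 1
Reactants: 1 2,4,6-trihydroxybenzaldehyde
Product: 2 2,6-dihydroxy-4-methoxybenzaldehyde
Conditions: Me2SO4 (1.0 equiv), K2CO3 (1.0 equiv), acetone, 0 °C to rt
Reagents that add atoms: dimethyl sulfate, COS(=O)(=O)OC
Why: The 4-OH, para to the formyl group and outside its hydrogen-bonding reach, is the most acidic and most accessible phenol, so one equivalent of base and alkylating agent should give the 4-O-methyl ether (Williamson etherification) and leave the two ortho hydroxyls free.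

Step 2
Reactants: 2 2,6-dihydroxy-4-methoxybenzaldehyde
Product: 3 2,6-bis(benzyloxy)-4-methoxybenzaldehyde
Conditions: BnBr (2.4 equiv), K2CO3 (3 equiv), DMF, 60 °C
Reagents that add atoms: benzyl bromide, BrCc1ccccc1
Why: Williamson etherification of both ortho phenols is driven by excess benzyl bromide in warm DMF, and benzyl ethers should survive the Grignard addition, MnO2 and the thermal cycloaddition and later fall to hydrogenolysis without loss of a methyl ether.

Step 3
Reactants: 3 2,6-bis(benzyloxy)-4-methoxybenzaldehyde; 4 1-propynylmagnesium bromide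
Product: 5 1-[2,6-bis(benzyloxy)-4-methoxyphenyl]but-2-yn-1-ol (racemic)
Conditions: THF, 0 °C to rt; then pH 7 aqueous buffer
Reagents that add atoms: none
Why: 1,2-Addition of an alkynyl Grignard reagent to a non-enolisable aldehyde; the carbinol centre forms as a racemate and is erased in step 4, and the neutral quench protects this easily ionised, electron-rich alcohol.

Step 4
Reactants: 5 1-[2,6-bis(benzyloxy)-4-methoxyphenyl]but-2-yn-1-ol
Product: 6 1-[2,6-bis(benzyloxy)-4-methoxyphenyl]but-2-yn-1-one
Conditions: MnO2 (15 equiv), CH2Cl2, rt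
Reagents that add atoms: none
Why: MnO2 oxidises the doubly activated (benzylic and propargylic) alcohol to the ynone under neutral conditions that leave benzyl ethers and the alkyne untouched.

Step 5
Reactants: 7 acetyl chloride; 8 1,1-dichloroethene
Product: 10 4,4-dichlorobut-3-en-2-one, via 4,4,4-trichlorobutan-2-one 9 (not isolated)
Conditions: AlCl3 (1.1 equiv), CH2Cl2, 0 °C to rt; ice water; then steam distillation
Reagents that add atoms: none
Why: Friedel–Crafts-type acylation of the alkene by the acylium ion gives the β-trichloro ketone after chloride capture, which should lose HCl to the conjugated β,β-dichlorovinyl ketone on steam distillation.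

Step 6
Reactants: 10 4,4-dichlorobut-3-en-2-one
Product: 11 4,4-dimethoxybut-3-en-2-one
Conditions: NaOMe (2.2 equiv), MeOH, 0 °C to rt
Reagents that add atoms: sodium methoxide, C[O-].[Na+]
Why: Two consecutive conjugate addition–elimination steps (vinylic substitution) by methoxide on the β,β-dichloroenone should give the acyl ketene acetal.

Step 7
Reactants: 11 4,4-dimethoxybut-3-en-2-one
Product: 12 1,1-dimethoxy-3-(trimethylsilyloxy)buta-1,3-diene
Conditions: TMSCl, Et3N, ZnCl2 (cat.), toluene, 40 °C; distillation
Reagents that add atoms: chlorotrimethylsilane, C[Si](C)(C)Cl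
Why: Soft enolisation and O-silylation of the methyl ketone, the only enolisable position, is the standard preparation of 2-siloxydienes and should give the diene, which is distilled and used fresh.

Step 8
Reactants: 6 1-[2,6-bis(benzyloxy)-4-methoxyphenyl]but-2-yn-1-one; 12 1,1-dimethoxy-3-(trimethylsilyloxy)buta-1,3-diene
Product: 15 [2,6-bis(benzyloxy)-4-methoxyphenyl](4-hydroxy-2-methoxy-6-methylphenyl)methanone, via cyclohexadiene cycloadduct 13 (not isolated), via aryl trimethylsilyl ether 14 (not isolated)
Conditions: 12 (2.5 equiv), toluene, 110 °C, sealed tube; then 1 M HCl, THF, rt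
Reagents that add atoms: none
Why: The electron-rich diene 12 and the electron-poor alkyne of 6 should combine in a thermal, normal-electron-demand but strongly asynchronous [4+2] cycloaddition, in which the CH2 terminus of 12 (made nucleophilic by the 3-siloxy group and, through the diene, by the ketene acetal) bonds first to the methyl-bearing alkyne carbon β to the carbonyl and the ketene acetal carbon then bonds to the acyl-bearing carbon. The closest known reaction type is the Diels–Alder benzannulation of 1,1-dialkoxy-3-siloxybutadienes with acetylenic esters and ketones, which gives resorcinol monoethers. The single new ring, the six-membered carbocycle that becomes ring B, is closed by this intermolecular [4+2] union of the four diene carbons with the two alkyne carbons; the 1,4-cyclohexadiene 13 then ionises at its ketal carbon to an arenium-type cation that loses a proton from the ring CH2, so methanol leaves and arene 14 forms, and dilute acid cleaves the silyl ether. No stereocentre is created. The step needs regioselectivity (ketal carbon next to the acyl carbon, hence OMe ortho and OH para to the ketone) and chemoselectivity for the alkyne over the carbonyl group; the first follows from the matched polarisation of ynone and diene, the second from the absence of a Lewis acid, and the two ortho benzyloxy groups twist ring A out of conjugation so that the ketone keeps the alkyne electron-poor.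

Step 9
Reactants: 15 [2,6-bis(benzyloxy)-4-methoxyphenyl](4-hydroxy-2-methoxy-6-methylphenyl)methanone
Product: 16 (2,6-dihydroxy-4-methoxyphenyl)(4-hydroxy-2-methoxy-6-methylphenyl)methanone
Conditions: H2 (1 atm), Pd/C (10 wt %), EtOAc–MeOH, rt
Reagents that add atoms: none
Why: Hydrogenolysis of aryl benzyl ethers over palladium on carbon; the tetra-ortho-substituted diaryl ketone and the methyl ethers should be inert under one atmosphere of hydrogen at room temperature.

Step 10
Reactants: 6 1-[2,6-bis(benzyloxy)-4-methoxyphenyl]but-2-yn-1-one; 17 1-methoxy-1,3-bis(trimethylsilyloxy)buta-1,3-diene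
Product: 20 [2,6-bis(benzyloxy)-4-methoxyphenyl](2,4-dihydroxy-6-methylphenyl)methanone, via mixed-ketal cycloadduct 18 (not isolated), via bis(trimethylsilyl) ether 19 (not isolated)
Conditions: 17 (2.5 equiv), toluene, 90 °C; then 1 M HCl, THF, rt
Reagents that add atoms: none
Why: The same Diels–Alder benzannulation with the mixed methyl trimethylsilyl ketene acetal diene should bond the CH2 terminus to the methyl-bearing alkyne carbon again; the cycloadduct (one ketal stereocentre, racemic and destroyed on aromatisation) loses methanol in preference to silanol, as mixed vinylketene acetals are known to do, and acid work-up frees both hydroxyls of ring B.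

Step 11
Reactants: 20 [2,6-bis(benzyloxy)-4-methoxyphenyl](2,4-dihydroxy-6-methylphenyl)methanone
Product: 21 (2,6-dihydroxy-4-methoxyphenyl)(2,4-dihydroxy-6-methylphenyl)methanone
Conditions: H2 (1 atm), Pd/C (10 wt %), EtOAc–MeOH, rt
Reagents that add atoms: none
Why: Hydrogenolysis of the two aryl benzyl ethers as in step 9, with the hindered ketone and the methyl ether expected to stay intact.

Step 12
Reactants: 16 (2,6-dihydroxy-4-methoxyphenyl)(4-hydroxy-2-methoxy-6-methylphenyl)methanone
Product: 22 {3-[(dimethylamino)methyl]-2,6-dihydroxy-4-methoxyphenyl}(4-hydroxy-2-methoxy-6-methylphenyl)methanone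
Conditions: CH2=NMe2+ I− (1.0 equiv), MeCN, 0 °C to rt; then aq. NaHCO3; used without chromatography
Reagents that add atoms: N,N-dimethylmethyleneiminium iodide, C=[N+](C)C.[I-]
Why: Mannich-type electrophilic aminomethylation with a preformed iminium salt and no added base should take place on the neutral ring A, whose C3 and C5 are equivalent and activated by three ortho/para oxygen donors against two for ring B, and protonation of the product amine by the HI released slows a second substitution.

Step 13
Reactants: 22 {3-[(dimethylamino)methyl]-2,6-dihydroxy-4-methoxyphenyl}(4-hydroxy-2-methoxy-6-methylphenyl)methanone; 21 (2,6-dihydroxy-4-methoxyphenyl)(2,4-dihydroxy-6-methylphenyl)methanone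
Product: 24 [3-{[3-(2,4-dihydroxy-6-methylbenzoyl)-2,4-dihydroxy-6-methoxyphenyl]methyl}-2,6-dihydroxy-4-methoxyphenyl](4-hydroxy-2-methoxy-6-methylphenyl)methanone (target), via ortho-quinone methide 23 (not isolated)
Conditions: 21 (2 equiv), 1,4-dioxane, 90 °C, N2 stream
Reagents that add atoms: none
Why: Thermal loss of dimethylamine from the ortho-hydroxybenzylamine should give an ortho-quinone methide that is captured at C3 of ring A of 21 (conjugate addition, a Friedel–Crafts alkylation, the classical Mannich-base route to unsymmetrical methylene-bis-phloroglucinols), and the excess of 21 with neutral, base-free conditions limits self-condensation, over-alkylation and xanthone formation.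

Compound list
1 | 2,4,6-trihydroxybenzaldehyde | Oc1cc(O)c(C=O)c(O)c1 | starting material
2 | 2,6-dihydroxy-4-methoxybenzaldehyde | COc1cc(O)c(C=O)c(O)c1 | intermediate
3 | 2,6-bis(benzyloxy)-4-methoxybenzaldehyde | COc1cc(OCc2ccccc2)c(C=O)c(OCc2ccccc2)c1 | intermediate
4 | 1-propynylmagnesium bromide | CC#C[Mg]Br | starting material
5 | 1-[2,6-bis(benzyloxy)-4-methoxyphenyl]but-2-yn-1-ol (racemic) | CC#CC(O)c1c(OCc2ccccc2)cc(OC)cc1OCc1ccccc1 | intermediate
6 | 1-[2,6-bis(benzyloxy)-4-methoxyphenyl]but-2-yn-1-one | CC#CC(=O)c1c(OCc2ccccc2)cc(OC)cc1OCc1ccccc1 | intermediate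
7 | acetyl chloride | CC(=O)Cl | starting material
8 | 1,1-dichloroethene | C=C(Cl)Cl | starting material
9 | 4,4,4-trichlorobutan-2-one | CC(=O)CC(Cl)(Cl)Cl | intermediate (not isolated)
10 | 4,4-dichlorobut-3-en-2-one | CC(=O)C=C(Cl)Cl | intermediate
11 | 4,4-dimethoxybut-3-en-2-one | CC(=O)C=C(OC)OC | intermediate
12 | 1,1-dimethoxy-3-(trimethylsilyloxy)buta-1,3-diene | COC(OC)=CC(=C)O[Si](C)(C)C | intermediate
13 | [2,6-bis(benzyloxy)-4-methoxyphenyl][6,6-dimethoxy-2-methyl-4-(trimethylsilyloxy)cyclohexa-1,4-dien-1-yl]methanone | COc1cc(OCc2ccccc2)c(C(=O)C2=C(C)CC(O[Si](C)(C)C)=CC2(OC)OC)c(OCc2ccccc2)c1 | intermediate (not isolated)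
14 | [2,6-bis(benzyloxy)-4-methoxyphenyl][2-methoxy-6-methyl-4-(trimethylsilyloxy)phenyl]methanone | COc1cc(OCc2ccccc2)c(C(=O)c2c(C)cc(O[Si](C)(C)C)cc2OC)c(OCc2ccccc2)c1 | intermediate (not isolated)
15 | [2,6-bis(benzyloxy)-4-methoxyphenyl](4-hydroxy-2-methoxy-6-methylphenyl)methanone | COc1cc(OCc2ccccc2)c(C(=O)c2c(C)cc(O)cc2OC)c(OCc2ccccc2)c1 | intermediate
16 | (2,6-dihydroxy-4-methoxyphenyl)(4-hydroxy-2-methoxy-6-methylphenyl)methanone | COc1cc(O)c(C(=O)c2c(C)cc(O)cc2OC)c(O)c1 | intermediate
17 | 1-methoxy-1,3-bis(trimethylsilyloxy)buta-1,3-diene (geometry at C1=C2 as supplied; it is lost in the product) | COC(O[Si](C)(C)C)=CC(=C)O[Si](C)(C)C | starting material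
18 | [2,6-bis(benzyloxy)-4-methoxyphenyl][6-methoxy-2-methyl-4,6-bis(trimethylsilyloxy)cyclohexa-1,4-dien-1-yl]methanone (racemic at C6) | COc1cc(OCc2ccccc2)c(C(=O)C2=C(C)CC(O[Si](C)(C)C)=CC2(OC)O[Si](C)(C)C)c(OCc2ccccc2)c1 | intermediate (not isolated)
19 | [2,6-bis(benzyloxy)-4-methoxyphenyl][2-methyl-4,6-bis(trimethylsilyloxy)phenyl]methanone | COc1cc(OCc2ccccc2)c(C(=O)c2c(C)cc(O[Si](C)(C)C)cc2O[Si](C)(C)C)c(OCc2ccccc2)c1 | intermediate (not isolated)
20 | [2,6-bis(benzyloxy)-4-methoxyphenyl](2,4-dihydroxy-6-methylphenyl)methanone | COc1cc(OCc2ccccc2)c(C(=O)c2c(C)cc(O)cc2O)c(OCc2ccccc2)c1 | intermediate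
21 | (2,6-dihydroxy-4-methoxyphenyl)(2,4-dihydroxy-6-methylphenyl)methanone | COc1cc(O)c(C(=O)c2c(C)cc(O)cc2O)c(O)c1 | intermediate
22 | {3-[(dimethylamino)methyl]-2,6-dihydroxy-4-methoxyphenyl}(4-hydroxy-2-methoxy-6-methylphenyl)methanone | COc1cc(O)c(C(=O)c2c(C)cc(O)cc2OC)c(O)c1CN(C)C | intermediate
23 | 3-hydroxy-2-(4-hydroxy-2-methoxy-6-methylbenzoyl)-5-methoxy-6-methylidenecyclohexa-2,4-dien-1-one | C=C1C(OC)=CC(O)=C(C(=O)c2c(C)cc(O)cc2OC)C1=O | intermediate (not isolated)
24 | [3-{[3-(2,4-dihydroxy-6-methylbenzoyl)-2,4-dihydroxy-6-methoxyphenyl]methyl}-2,6-dihydroxy-4-methoxyphenyl](4-hydroxy-2-methoxy-6-methylphenyl)methanone, CNP0596095.0, no stereocentre | COc1cc(O)c(C(=O)c2c(C)cc(O)cc2O)c(O)c1Cc1c(OC)cc(O)c(C(=O)c2c(C)cc(O)cc2OC)c1O | target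

Total step count: 13. Longest linear sequence: 8 steps (1, 2, 3, 4, 8, 9, 12, 13).

Steps most likely to fail

Step 8. The cycloaddition to the β-methyl, sterically shielded ynone may be slower than the thermal or hydrolytic decay of the ketene acetal diene, or the diene may add only in open-chain Michael fashion without ring closure. The fallback sets out from aldehyde 3 and comes back at 16, joining the two rings by organolithium addition instead of building ring B. Commercial 3-methoxy-5-methylphenol would be brominated para to the hydroxyl (NBS, MeCN, 0 °C) to 4-bromo-3-methoxy-5-methylphenol F1, with any ortho isomer removed at this stage. Benzylation (BnBr, K2CO3, DMF) would give 5-(benzyloxy)-2-bromo-1-methoxy-3-methylbenzene F2. Bromine–lithium exchange (n-BuLi, THF, −78 °C) and addition to 3 would give racemic [2,6-bis(benzyloxy)-4-methoxyphenyl][4-(benzyloxy)-2-methoxy-6-methylphenyl]methanol F3. MnO2 in CH2Cl2 would oxidise this to [2,6-bis(benzyloxy)-4-methoxyphenyl][4-(benzyloxy)-2-methoxy-6-methylphenyl]methanone F4, and hydrogenolysis (H2, Pd/C) of all three benzyl ethers would deliver 16.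

Step 13. The quinone methide may be captured by a second molecule of 22 or by the product (self-condensation and over-alkylation). The more electron-rich of the two rings of 21 may also fail to dominate, so that bonding occurs through the resorcinol ring B. The fallback sets out from 20 and comes back at 24, masking ring B of the dihydroxy half as esters during the coupling. Acylation of 20 (PivCl, Et3N, DMAP, CH2Cl2) would give [2,6-bis(benzyloxy)-4-methoxyphenyl][2,4-bis(2,2-dimethylpropanoyloxy)-6-methylphenyl]methanone F5. Hydrogenolysis (H2, Pd/C) would give (2,6-dihydroxy-4-methoxyphenyl)[2,4-bis(2,2-dimethylpropanoyloxy)-6-methylphenyl]methanone F6, in which only ring A remains nucleophilic. Heating F6 with 22 (1,4-dioxane, 90 °C) would give the methylene-bridged dipivalate F7, and K2CO3 in MeOH at rt would remove both esters to give 24.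

Step 10. The mixed ketal may lose silanol instead of methanol, which would return 15 and not 20, and the bis-silyl diene may decay thermally before it adds to the ynone. The fallback sets out from aldehyde 3 and comes back at 21. Commercial orcinol (5-methylbenzene-1,3-diol) would be dibenzylated (BnBr, K2CO3, DMF) to 1,3-bis(benzyloxy)-5-methylbenzene F8 and brominated ortho to the methyl group (NBS, MeCN) to 1,5-bis(benzyloxy)-2-bromo-3-methylbenzene F9. Bromine–lithium exchange (n-BuLi, THF, −78 °C) and addition to 3 would give racemic [2,6-bis(benzyloxy)-4-methoxyphenyl][2,4-bis(benzyloxy)-6-methylphenyl]methanol F10. MnO2 would oxidise this to [2,6-bis(benzyloxy)-4-methoxyphenyl][2,4-bis(benzyloxy)-6-methylphenyl]methanone F11, and hydrogenolysis (H2, Pd/C) of the four benzyl ethers would deliver 21.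

Further compounds
F1 | step 8 | 4-bromo-3-methoxy-5-methylphenol | COc1cc(O)cc(C)c1Br
F2 | step 8 | 5-(benzyloxy)-2-bromo-1-methoxy-3-methylbenzene | COc1cc(OCc2ccccc2)cc(C)c1Br
F3 | step 8 | [2,6-bis(benzyloxy)-4-methoxyphenyl][4-(benzyloxy)-2-methoxy-6-methylphenyl]methanol (racemic) | COc1cc(OCc2ccccc2)c(C(O)c2c(C)cc(OCc3ccccc3)cc2OC)c(OCc2ccccc2)c1
F4 | step 8 | [2,6-bis(benzyloxy)-4-methoxyphenyl][4-(benzyloxy)-2-methoxy-6-methylphenyl]methanone | COc1cc(OCc2ccccc2)c(C(=O)c2c(C)cc(OCc3ccccc3)cc2OC)c(OCc2ccccc2)c1
F5 | step 13 | [2,6-bis(benzyloxy)-4-methoxyphenyl][2,4-bis(2,2-dimethylpropanoyloxy)-6-methylphenyl]methanone | COc1cc(OCc2ccccc2)c(C(=O)c2c(C)cc(OC(=O)C(C)(C)C)cc2OC(=O)C(C)(C)C)c(OCc2ccccc2)c1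
F6 | step 13 | (2,6-dihydroxy-4-methoxyphenyl)[2,4-bis(2,2-dimethylpropanoyloxy)-6-methylphenyl]methanone | COc1cc(O)c(C(=O)c2c(C)cc(OC(=O)C(C)(C)C)cc2OC(=O)C(C)(C)C)c(O)c1
F7 | step 13 | 2′,4′-di-O-pivaloyl derivative of 24 (both esters on ring B of the dihydroxy half) | COc1cc(O)c(C(=O)c2c(C)cc(OC(=O)C(C)(C)C)cc2OC(=O)C(C)(C)C)c(O)c1Cc1c(OC)cc(O)c(C(=O)c2c(C)cc(O)cc2OC)c1O
F8 | step 10 | 1,3-bis(benzyloxy)-5-methylbenzene | Cc1cc(OCc2ccccc2)cc(OCc2ccccc2)c1
F9 | step 10 | 1,5-bis(benzyloxy)-2-bromo-3-methylbenzene | Cc1cc(OCc2ccccc2)cc(OCc2ccccc2)c1Br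
F10 | step 10 | [2,6-bis(benzyloxy)-4-methoxyphenyl][2,4-bis(benzyloxy)-6-methylphenyl]methanol (racemic) | COc1cc(OCc2ccccc2)c(C(O)c2c(C)cc(OCc3ccccc3)cc2OCc2ccccc2)c(OCc2ccccc2)c1
F11 | step 10 | [2,6-bis(benzyloxy)-4-methoxyphenyl][2,4-bis(benzyloxy)-6-methylphenyl]methanone | COc1cc(OCc2ccccc2)c(C(=O)c2c(C)cc(OCc3ccccc3)cc2OCc2ccccc2)c(OCc2ccccc2)c1
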